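**Retrosynthetic overview** (germacrane numbering: ring C1–C10, methyls on C4 and C10, isopropyl on C7, esters on C2 and C6; TBS = tert-butyldimethylsilyl)

1. Target 28 ← acylation (C2 angelate, C6 acetate) ← diepoxy diol 24 ← hydroxyl-directed, peripheral bis-epoxidation of (E,E)-germacra-1(10),4-diene-2,6-diol 23, which sets C1, C10, C4 and C5.
2. The ten-membered carbocycle is made by Ramberg–Bäcklund ring contraction of the 11-membered cyclic sulfone 18 (sulfur between C8 and C9): SO2 leaves, C8–C9 forms, and the new C8=C9 bond is then saturated with diimide.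
3. Enabling feature: C8–C9 is the only CH2–CH2 bond of the ring and C9 is allylic to the C10=C1 alkene, so a sulfone placed there is doubly activated, closes as a thiacycle from a dibromide and Na2S, and leaves no trace after extrusion and reduction.
4. Acyclic chain C9→C8 from prenal: Denmark vinylogous aldol (C2–C3 bond, C2 stereocentre, E-C4=C5), SeO2 hydroxylation (C9), Evans Mg anti-aldol (C6–C7 bond, C6 and C7 stereocentres).
5. Ring order: 11-membered thiacycle (step 13) → 10-membered carbocycle (step 15) → the two oxiranes (step 18).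

Key step: step 15

Assumption: compounds 1, 3, 10 and 25 are bought; the catalyst antipode in step 2 and the auxiliary antipode in step 8 are those that the published induction models assign to the drawn configurations, and the mirror-image reagent would be used if a model proved wrong for these substrates.

**Route**

Step 1
Reactants: 1 methyl 3-methylbut-2-enoate
Product: 2 tert-butyl[(1-methoxy-3-methylbuta-1,3-dien-1-yl)oxy]dimethylsilane
Conditions: LDA, THF, −78 °C; TBSCl, DMPU, −78 °C → rt
Reagents that add atoms: tert-butyldimethylsilyl chloride, CC(C)(C)[Si](C)(C)Cl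
Why: Kinetic γ-deprotonation of the senecioate and O-silylation of the extended enolate should give the silyl dienol ether, the standard donor for vinylogous Mukaiyama aldol reactions.

Step 2
Reactants: 2 silyl dienol ether; 3 3-methylbut-2-enal (prenal)
Product: 4 methyl (2E,5R)-5-hydroxy-3,7-dimethylocta-2,6-dienoate
Conditions: SiCl4, (R,R)-Denmark bisphosphoramide (5 mol %), i-Pr2NEt (cat.), CH2Cl2, −78 °C; aq. NaHCO3
Reagents that add atoms: none
Why: Denmark's Lewis-base-activated SiCl4 vinylogous Mukaiyama aldol should add the dienolate through its γ-carbon to one face of the catalyst-bound enal, setting C2 (R) under catalyst control and giving the (E)-trisubstituted enoate that becomes C4=C5.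

Step 3
Reactants: 4 hydroxy ester
Product: 5 methyl (2E,5R)-5-[(TBS)oxy]-3,7-dimethylocta-2,6-dienoate
Conditions: TBSCl, imidazole, DMF, rt
Reagents that add atoms: tert-butyldimethylsilyl chloride, CC(C)(C)[Si](C)(C)Cl
Why: Standard silylation protects the secondary allylic C2 hydroxyl against the oxidations that follow.

Step 4
Reactants: 5 silyl ether
Product: 6 methyl (2E,5R,6E)-5-[(TBS)oxy]-8-hydroxy-3,7-dimethylocta-2,6-dienoate
Conditions: SeO2 (0.3 equiv), t-BuOOH, salicylic acid (cat.), CH2Cl2, rt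
Reagents that add atoms: tert-butyl hydroperoxide, CC(C)(C)OO
Why: Sharpless SeO2/t-BuOOH allylic hydroxylation (ene reaction, then [2,3]-shift) should attack only the electron-rich isopropylidene alkene and, by the usual rule, its (E)-methyl group, giving the (E)-allylic alcohol that becomes C9, while the electron-poor enoate alkene stays inert.

Step 5
Reactants: 6 allylic alcohol
Product: 7 methyl (2E,5R,6E)-5,8-bis[(TBS)oxy]-3,7-dimethylocta-2,6-dienoate
Conditions: TBSCl, imidazole, DMF, rt
Reagents that add atoms: tert-butyldimethylsilyl chloride, CC(C)(C)[Si](C)(C)Cl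
Why: Silylation of the primary allylic alcohol masks C9 as an ether that can later be removed selectively in the presence of the secondary silyl ethers.

Step 6
Reactants: 7 bis-silyl ester
Product: 8 (2E,5R,6E)-5,8-bis[(TBS)oxy]-3,7-dimethylocta-2,6-dien-1-ol
Conditions: DIBAL-H (2.5 equiv), CH2Cl2, −78 °C; Rochelle salt
Reagents that add atoms: none
Why: DIBAL-H 1,2-reduction of the α,β-unsaturated ester should give the allylic alcohol without touching silyl ethers or alkene geometry.

Step 7
Reactants: 8 allylic alcohol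
Product: 9 (2E,5R,6E)-5,8-bis[(TBS)oxy]-3,7-dimethylocta-2,6-dienal
Conditions: MnO2, CH2Cl2, rt
Reagents that add atoms: none
Why: MnO2 oxidises only the primary allylic alcohol and should give the (E)-enal without isomerisation.

Step 8
Reactants: 9 enal; 10 (4R)-4-benzyl-3-(3-methylbutanoyl)-1,3-oxazolidin-2-one
Product: 12 (4R)-4-benzyl-3-[(2S,3S,4E,7R,8E)-7,10-bis[(TBS)oxy]-3-hydroxy-5,9-dimethyl-2-(propan-2-yl)deca-4,8-dienoyl]-1,3-oxazolidin-2-one, via trimethylsilyl ether 11 (not isolated)
Conditions: MgCl2 (0.2 equiv), Et3N, TMSCl, EtOAc, rt; then PPTS, MeOH, 0 °C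
Reagents that add atoms: none
Why: Evans MgCl2-catalysed anti-aldol reaction (soft enolisation with in situ silyl trapping) should let the Mg-chelated (Z)-enolate react on the face opposite the benzyl group with the non-enolisable enal through a boat-like transition state, setting C7 and C6 anti under auxiliary control, after which PPTS/MeOH removes the TMS group.

Step 9
Reactants: 12 aldol adduct
Product: 13 (4R)-4-benzyl-3-[(2S,3S,4E,7R,8E)-3,7,10-tris[(TBS)oxy]-5,9-dimethyl-2-(propan-2-yl)deca-4,8-dienoyl]-1,3-oxazolidin-2-one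
Conditions: TBSOTf, 2,6-lutidine, CH2Cl2, −78 → 0 °C
Reagents that add atoms: tert-butyldimethylsilyl triflate, CC(C)(C)[Si](C)(C)OS(=O)(=O)C(F)(F)F
Why: The silyl triflate silylates the hindered secondary C6 hydroxyl under non-epimerising conditions, which also blocks retro-aldol cleavage in the next step.

Step 10
Reactants: 13 silylated imide
Product: 14 (2R,3S,4E,7R,8E)-3,7,10-tris[(TBS)oxy]-5,9-dimethyl-2-(propan-2-yl)deca-4,8-dien-1-ol
Conditions: LiBH4, MeOH (1.1 equiv), Et2O, 0 °C
Reagents that add atoms: none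
Why: Reductive cleavage of the N-acyloxazolidinone with LiBH4 should give the primary alcohol (C8) without epimerising C7 and return the auxiliary.

Step 11
Reactants: 14 tris-silyl ether
Product: 15 (2E,4R,6E,8S,9R)-4,8-bis[(TBS)oxy]-2,6-dimethyl-9-(propan-2-yl)deca-2,6-diene-1,10-diol
Conditions: HF·pyridine, pyridine, THF, 0 °C
Reagents that add atoms: none
Why: Buffered HF·pyridine cleaves the unhindered primary allylic TBS ether much faster than the two secondary ones, freeing C9–OH beside C8–OH.

Step 12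
Reactants: 15 diol
Product: 16 (2E,4R,6E,8S,9S)-1,10-dibromo-4,8-bis[(TBS)oxy]-2,6-dimethyl-9-(propan-2-yl)deca-2,6-diene
Conditions: CBr4, PPh3, CH2Cl2, 0 °C
Reagents that add atoms: carbon tetrabromide, BrC(Br)(Br)Br
Why: The Appel reaction converts both primary alcohols (allylic C9 and alkyl C8) into bromides by SN2 at carbon under neutral conditions, without allylic transposition.

Step 13
Reactants: 16 dibromide
Product: 17 (3E,5R,7E,9S,10S)-5,9-bis[(TBS)oxy]-3,7-dimethyl-10-(propan-2-yl)-1-thiacycloundeca-3,7-diene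
Conditions: Na2S·9H2O, DMF, high dilution (syringe pump), rt → 40 °C
Reagents that add atoms: sodium sulfide, [Na+].[Na+].[S-2]
Why: Double SN2 alkylation of sulfide (allylic bromide first, then the thiolate on the C8 bromide) under high dilution should close the 11-membered thiacycle, whose long C–S bonds make it easier to form than a ten-membered carbocycle.

Step 14
Reactants: 17 thiacycle
Product: 18 (3E,5R,7E,9S,10S)-5,9-bis[(TBS)oxy]-3,7-dimethyl-10-(propan-2-yl)-1-thiacycloundeca-3,7-diene 1,1-dioxide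
Conditions: (NH4)6Mo7O24·4H2O (10 mol %), 30 % H2O2, EtOH, 0 °C → rt
Reagents that add atoms: hydrogen peroxide, OO
Why: Molybdate-catalysed peroxide oxidation is chemoselective for sulfide → sulfone in the presence of trisubstituted alkenes and silyl ethers.

Step 15
Reactants: 18 cyclic sulfone
Product: 21 (1(10)E,4E)-(2R,6R,7R)-2,6-bis[(TBS)oxy]germacra-1(10),4,8-triene, via α-bromo sulfone 19 (not isolated), via episulfone 20 (not isolated)
Conditions: CBr2F2, KOH/Al2O3, t-BuOH/CH2Cl2, 0 °C → rt
Reagents that add atoms: none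
Why: Ramberg–Bäcklund ring contraction in Chan's one-flask form: KOH on alumina deprotonates the doubly activated allylic α-carbon C9, CBr2F2 brominates it (19), the α'-carbanion at C8 displaces bromide in a 1,3-elimination to the bicyclic episulfone 20, and this loses SO2 cheletropically. The closest known reaction type is the Ramberg–Bäcklund contraction of macrocyclic allylic or benzylic sulfones to strained medium-ring polyenes. The ten-membered carbocycle is closed in the 3-exo-tet step that forms the C8–C9 σ-bond of the thiirane dioxide, that is inside an existing 11-membered ring, so no macrocyclisation entropy is paid and SO2 loss pays for the strain of the E,E-cyclodecadiene. No lasting stereocentre is created: C8 and C9 become sp2, the C8=C9 geometry is irrelevant because the bond is saturated in step 16, and C2, C6, C7 and both E-alkenes are untouched. The step needs only that halogenation occur at an α-carbon (either gives the same episulfone) and that the alkenes be spared, which CBr2F2 (no dihalocarbene adducts) and silyl protection of both alcohols (no alkoxide, hence no oxy-Cope or fragmentation pathway) should secure.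

Step 16
Reactants: 21 triene
Product: 22 (1(10)E,4E)-(2R,6R,7S)-2,6-bis[(TBS)oxy]germacra-1(10),4-diene
Conditions: 2-nitrobenzenesulfonyl hydrazide, Et3N, CH2Cl2, rt
Reagents that add atoms: none
Why: Diimide generated in situ should reduce the disubstituted C8=C9 bond of the diene by concerted syn hydrogen transfer much faster than either trisubstituted alkene, and no stereocentre is formed.

Step 17
Reactants: 22 bis-silyl ether
Product: 23 (1(10)E,4E)-(2R,6R,7S)-germacra-1(10),4-diene-2,6-diol
Conditions: TBAF, AcOH (1:1), THF, rt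
Reagents that add atoms: none
Why: Acetic-acid-buffered fluoride removes both silyl groups without generating a free C2 alkoxide, which in this 3-oxy-1,5-diene would invite anionic oxy-Cope rearrangement.

Step 18
Reactants: 23 diene diol
Product: 24 (1S,2R,4S,5S,6R,7S,10S)-1,10:4,5-diepoxygermacrane-2,6-diol
Conditions: mCPBA (2.2 equiv), NaHCO3, CH2Cl2, 0 °C
Reagents that add atoms: 3-chloroperbenzoic acid, OOC(=O)c1cccc(Cl)c1
Why: Peracid epoxidation should occur on the exposed peripheral face of each E-trisubstituted alkene, which is also the face of its allylic hydroxyl (Henbest hydrogen-bond delivery; A(1,3) strain with the cis C-methyl holds H2 and H6 in the alkene planes and the OH groups outside), giving the two threo epoxy alcohols and so setting C1, C10, C4 and C5.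

Step 19
Reactants: 24 diepoxy diol; 25 angelic acid
Product: 27 (1S,2R,4S,5S,6R,7S,10S)-1,10:4,5-diepoxy-6-hydroxygermacran-2-yl (2Z)-2-methylbut-2-enoate, via mixed anhydride 26 (not isolated)
Conditions: 25, 2,4,6-trichlorobenzoyl chloride, Et3N, toluene, rt; then 24, DMAP, toluene, rt → 50 °C
Reagents that add atoms: none
Why: Yamaguchi esterification through the mixed anhydride should acylate the less hindered C2 hydroxyl (C6–OH is flanked by the isopropyl-bearing C7) and is the established way to make angelates without Z → E isomerisation to the tiglate.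

Step 20
Reactants: 27 mono-angelate
Product: 28 (1S,2R,4S,5S,6R,7S,10S)-6-acetoxy-1,10:4,5-diepoxygermacran-2-yl (2Z)-2-methylbut-2-enoate (CNP0311463.1)
Conditions: Ac2O, DMAP (cat.), pyridine, rt
Reagents that add atoms: acetic anhydride, CC(=O)OC(C)=O
Why: DMAP-catalysed acetylation of the remaining hindered secondary C6 hydroxyl should proceed without affecting the epoxides or the angelate.

**Compound list**

1 | methyl 3-methylbut-2-enoate | COC(=O)C=C(C)C | starting material
2 | tert-butyl[(1-methoxy-3-methylbuta-1,3-dien-1-yl)oxy]dimethylsilane | C=C(C)C=C(OC)O[Si](C)(C)C(C)(C)C | intermediate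
3 | 3-methylbut-2-enal (prenal) | CC(C)=CC=O | starting material
4 | methyl (2E,5R)-5-hydroxy-3,7-dimethylocta-2,6-dienoate | CC(C)=C[C@H](O)C/C(C)=C/C(=O)OC | intermediate
5 | methyl (2E,5R)-5-[(TBS)oxy]-3,7-dimethylocta-2,6-dienoate | CC(C)=C[C@H](O[Si](C)(C)C(C)(C)C)C/C(C)=C/C(=O)OC | intermediate
6 | methyl (2E,5R,6E)-5-[(TBS)oxy]-8-hydroxy-3,7-dimethylocta-2,6-dienoate | OC/C(C)=C/[C@H](O[Si](C)(C)C(C)(C)C)C/C(C)=C/C(=O)OC | intermediate
7 | methyl (2E,5R,6E)-5,8-bis[(TBS)oxy]-3,7-dimethylocta-2,6-dienoate | CC(C)(C)[Si](C)(C)OC/C(C)=C/[C@H](O[Si](C)(C)C(C)(C)C)C/C(C)=C/C(=O)OC | intermediate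
8 | (2E,5R,6E)-5,8-bis[(TBS)oxy]-3,7-dimethylocta-2,6-dien-1-ol | CC(C)(C)[Si](C)(C)OC/C(C)=C/[C@H](O[Si](C)(C)C(C)(C)C)C/C(C)=C/CO | intermediate
9 | (2E,5R,6E)-5,8-bis[(TBS)oxy]-3,7-dimethylocta-2,6-dienal | CC(C)(C)[Si](C)(C)OC/C(C)=C/[C@H](O[Si](C)(C)C(C)(C)C)C/C(C)=C/C=O | intermediate
10 | (4R)-4-benzyl-3-(3-methylbutanoyl)-1,3-oxazolidin-2-one | CC(C)CC(=O)N1[C@H](Cc2ccccc2)COC1=O | starting material
11 | 3-O-trimethylsilyl ether of aldol adduct 12 | CC(C)(C)[Si](C)(C)OC/C(C)=C/[C@H](O[Si](C)(C)C(C)(C)C)C/C(C)=C/[C@H](O[Si](C)(C)C)[C@H](C(C)C)C(=O)N1[C@H](Cc2ccccc2)COC1=O | intermediate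
12 | (4R)-4-benzyl-3-[(2S,3S,4E,7R,8E)-7,10-bis[(TBS)oxy]-3-hydroxy-5,9-dimethyl-2-(propan-2-yl)deca-4,8-dienoyl]-1,3-oxazolidin-2-one | CC(C)(C)[Si](C)(C)OC/C(C)=C/[C@H](O[Si](C)(C)C(C)(C)C)C/C(C)=C/[C@H](O)[C@H](C(C)C)C(=O)N1[C@H](Cc2ccccc2)COC1=O | intermediate
13 | (4R)-4-benzyl-3-[(2S,3S,4E,7R,8E)-3,7,10-tris[(TBS)oxy]-5,9-dimethyl-2-(propan-2-yl)deca-4,8-dienoyl]-1,3-oxazolidin-2-one | CC(C)(C)[Si](C)(C)OC/C(C)=C/[C@H](O[Si](C)(C)C(C)(C)C)C/C(C)=C/[C@H](O[Si](C)(C)C(C)(C)C)[C@H](C(C)C)C(=O)N1[C@H](Cc2ccccc2)COC1=O | intermediate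
14 | (2R,3S,4E,7R,8E)-3,7,10-tris[(TBS)oxy]-5,9-dimethyl-2-(propan-2-yl)deca-4,8-dien-1-ol | CC(C)(C)[Si](C)(C)OC/C(C)=C/[C@H](O[Si](C)(C)C(C)(C)C)C/C(C)=C/[C@H](O[Si](C)(C)C(C)(C)C)[C@H](C(C)C)CO | intermediate
15 | (2E,4R,6E,8S,9R)-4,8-bis[(TBS)oxy]-2,6-dimethyl-9-(propan-2-yl)deca-2,6-diene-1,10-diol | OC/C(C)=C/[C@H](O[Si](C)(C)C(C)(C)C)C/C(C)=C/[C@H](O[Si](C)(C)C(C)(C)C)[C@H](C(C)C)CO | intermediate
16 | (2E,4R,6E,8S,9S)-1,10-dibromo-4,8-bis[(TBS)oxy]-2,6-dimethyl-9-(propan-2-yl)deca-2,6-diene | BrC/C(C)=C/[C@H](O[Si](C)(C)C(C)(C)C)C/C(C)=C/[C@H](O[Si](C)(C)C(C)(C)C)[C@H](C(C)C)CBr | intermediate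
17 | (3E,5R,7E,9S,10S)-5,9-bis[(TBS)oxy]-3,7-dimethyl-10-(propan-2-yl)-1-thiacycloundeca-3,7-diene | S1C/C(C)=C/[C@H](O[Si](C)(C)C(C)(C)C)C/C(C)=C/[C@H](O[Si](C)(C)C(C)(C)C)[C@H](C(C)C)C1 | intermediate
18 | 1,1-dioxide of 17 (11-membered cyclic sulfone) | O=S1(=O)C/C(C)=C/[C@H](O[Si](C)(C)C(C)(C)C)C/C(C)=C/[C@H](O[Si](C)(C)C(C)(C)C)[C@H](C(C)C)C1 | intermediate
19 | 2-bromo derivative of sulfone 18 (bromine on the allylic α-carbon, C9 of the germacrane numbering; configuration at that carbon open) | O=S1(=O)C(Br)/C(C)=C/[C@H](O[Si](C)(C)C(C)(C)C)C/C(C)=C/[C@H](O[Si](C)(C)C(C)(C)C)[C@H](C(C)C)C1 | intermediate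
20 | episulfone: 8,9-epithio-2,6-bis[(TBS)oxy]germacra-1(10),4-diene S,S-dioxide (11-thiabicyclo[8.1.0]undecadiene 11,11-dioxide; ring-fusion configuration open) | O=S1(=O)C2/C(C)=C/[C@H](O[Si](C)(C)C(C)(C)C)C/C(C)=C/[C@H](O[Si](C)(C)C(C)(C)C)[C@H](C(C)C)C12 | intermediate
21 | (1(10)E,4E)-(2R,6R,7R)-2,6-bis[(TBS)oxy]germacra-1(10),4,8-triene (C8=C9 geometry open) | C1=C/C(C)=C/[C@H](O[Si](C)(C)C(C)(C)C)C/C(C)=C/[C@H](O[Si](C)(C)C(C)(C)C)[C@@H]1C(C)C | intermediate
22 | (1(10)E,4E)-(2R,6R,7S)-2,6-bis[(TBS)oxy]germacra-1(10),4-diene | C1/C(C)=C/[C@H](O[Si](C)(C)C(C)(C)C)C/C(C)=C/[C@H](O[Si](C)(C)C(C)(C)C)[C@H](C(C)C)C1 | intermediate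
23 | (1(10)E,4E)-(2R,6R,7S)-germacra-1(10),4-diene-2,6-diol | C1/C(C)=C/[C@H](O)C/C(C)=C/[C@H](O)[C@H](C(C)C)C1 | intermediate
24 | (1S,2R,4S,5S,6R,7S,10S)-1,10:4,5-diepoxygermacrane-2,6-diol | C1[C@]2(C)O[C@H]2[C@H](O)C[C@]3(C)O[C@H]3[C@H](O)[C@H](C(C)C)C1 | intermediate
25 | angelic acid, (2Z)-2-methylbut-2-enoic acid | C/C=C(/C)C(=O)O | starting material
26 | angelic 2,4,6-trichlorobenzoic anhydride | C/C=C(/C)C(=O)OC(=O)c1c(Cl)cc(Cl)cc1Cl | intermediate
27 | (1S,2R,4S,5S,6R,7S,10S)-1,10:4,5-diepoxy-6-hydroxygermacran-2-yl (2Z)-2-methylbut-2-enoate | C1[C@]2(C)O[C@H]2[C@H](OC(=O)/C(C)=C\C)C[C@]3(C)O[C@H]3[C@H](O)[C@H](C(C)C)C1 | intermediate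
28 | (1S,2R,4S,5S,6R,7S,10S)-6-acetoxy-1,10:4,5-diepoxygermacran-2-yl (2Z)-2-methylbut-2-enoate | C/C=C(/C)C(=O)O[C@@H]1C[C@]2(C)O[C@H]2[C@H](OC(C)=O)[C@H](C(C)C)CC[C@]2(C)O[C@@H]12 | target

**Step count and risks**

Total step count: 20. Longest linear sequence: 20 steps (1 → 28; compounds 3, 10 and 25 enter as bought materials).

Steps most likely to fail:

1. Step 15 (key step). The allylic α-sulfonyl carbanion at C9 may expel the C2 silyloxy group by vinylogous 1,4-elimination instead of undergoing bromination and 1,3-elimination, or the strained conjugated triene may isomerise or decompose under the basic conditions. The fallback sets out from thiacycle 17 and avoids base and the sulfone altogether. Sulfur is extruded photochemically (hν 254 nm in trimethyl phosphite, the phosphite-mediated desulfurisation known for allylic and benzylic sulfides): the allylic C9–S bond is cleaved, the thiyl radical is desulfurised by the phosphite, and the C8 radical recombines with the allyl radical at C9. This is still a one-atom ring contraction of the 11-membered ring, gives the C8–C9 single bond directly and comes back to the route at 22, so steps 14–16 are skipped. No new compound is formed on this path (F0).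

2. Step 8. Soft enolisation of the α-isopropyl imide may be slow and the β,β-disubstituted enal a weak electrophile, so that conversion stalls or the anti selectivity erodes. The fallback sets out from enal 9 and changes the mode of stereocontrol. The dibutylboron (Z)-enolate of the same imide (4R)-4-benzyl-3-(3-methylbutanoyl)-1,3-oxazolidin-2-one (Bu2BOTf, i-Pr2NEt) is added to 9 precomplexed with Et2AlCl (Heathcock's open-transition-state anti-aldol of Evans boron enolates). This should give the anti adduct (4R)-4-benzyl-3-[(2S,3S,4E,7R,8E)-7,10-bis[(TBS)oxy]-3-hydroxy-5,9-dimethyl-2-(propan-2-yl)deca-4,8-dienoyl]-1,3-oxazolidin-2-one F1, identical to 12. Silylation (TBSOTf, 2,6-lutidine) gives the tris-silyl imide F2 (identical to 13), and LiBH4 cleavage gives 14, as in the main route.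

3. Step 19. Acylation may fail to discriminate between the two secondary hydroxyls, and forcing it may open an epoxide or isomerise the angelate. The fallback sets out from diepoxy diol 24 and reverses the order of ester introduction. Both hydroxyls are acetylated (Ac2O, DMAP, pyridine) to (1S,2R,4S,5S,6R,7S,10S)-1,10:4,5-diepoxygermacrane-2,6-diyl diacetate F3. The less hindered C2 acetate is then removed selectively (K2CO3, MeOH, 0 °C, or a lipase in buffer) to give (1S,2R,4S,5S,6R,7S,10S)-1,10:4,5-diepoxy-2-hydroxygermacran-6-yl acetate F4. Its only free hydroxyl is esterified with mixed anhydride 26 (DMAP, toluene), which comes back to the route at target 28.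

**Further compounds**

F0 | step 15 | none | none
F1 | step 8 | (4R)-4-benzyl-3-[(2S,3S,4E,7R,8E)-7,10-bis[(TBS)oxy]-3-hydroxy-5,9-dimethyl-2-(propan-2-yl)deca-4,8-dienoyl]-1,3-oxazolidin-2-one (identical to 12, here made from the boron enolate) | CC(C)(C)[Si](C)(C)OC/C(C)=C/[C@H](O[Si](C)(C)C(C)(C)C)C/C(C)=C/[C@H](O)[C@H](C(C)C)C(=O)N1[C@H](Cc2ccccc2)COC1=O
F2 | step 8 | (4R)-4-benzyl-3-[(2S,3S,4E,7R,8E)-3,7,10-tris[(TBS)oxy]-5,9-dimethyl-2-(propan-2-yl)deca-4,8-dienoyl]-1,3-oxazolidin-2-one (identical to 13) | CC(C)(C)[Si](C)(C)OC/C(C)=C/[C@H](O[Si](C)(C)C(C)(C)C)C/C(C)=C/[C@H](O[Si](C)(C)C(C)(C)C)[C@H](C(C)C)C(=O)N1[C@H](Cc2ccccc2)COC1=O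
F3 | step 19 | (1S,2R,4S,5S,6R,7S,10S)-1,10:4,5-diepoxygermacrane-2,6-diyl diacetate | C1[C@]2(C)O[C@H]2[C@H](OC(C)=O)C[C@]3(C)O[C@H]3[C@H](OC(C)=O)[C@H](C(C)C)C1
F4 | step 19 | (1S,2R,4S,5S,6R,7S,10S)-1,10:4,5-diepoxy-2-hydroxygermacran-6-yl acetate | C1[C@]2(C)O[C@H]2[C@H](O)C[C@]3(C)O[C@H]3[C@H](OC(C)=O)[C@H](C(C)C)C1
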